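**Retrosynthetic overview**

1. The target is fisetinidol-(4α→8)-catechin-(6→4β)-fisetinidol. It is unmasked last by hydrogenolysis of its deca-O-benzyl ether, and the flavan units are joined in the order C4–C8 bond first (from benzylated mollisacacidin and benzylated catechin), C4–C6 bond second.
2. The pyran ring (ring C) of the C6-linked 4β unit is not closed as such. It comes from a cis-2,3-disubstituted 2,3-dihydrobenzofuran, with ring D on one furan carbon and an aryl carbinol on the other, by a 1,2-shift of the aryl ether oxygen (five → six).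
3. Enabling feature (flavan numbering): in the five-membered ring (O1, C3, C4, C4a, C8a) O1 sits on C3, next to the exocyclic carbinol carbon C2, which is benzylic to the 3,4-dioxygenated ring B. C2 ionises, O1 bridges C2/C3, and water opens the bridge at C3 to give the less strained six-membered ring.
4. The dihydrobenzofuran comes from a (Z)-1,3-diarylpropene (epoxidation under allylic 1,3-strain control, 5-exo-tet closure). The alkene comes from an alkyne, and the alkyne from a catalytic asymmetric Friedel–Crafts reaction of C6 (ring D) of hepta-O-benzyl-fisetinidol-(4α→8)-catechin with an alkynyl ortho-quinone methide.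
5. Order of ring formation: the chroman systems of catechin and of the C8-linked unit are taken from the chiral pool (catechin, fustin); the furan ring is closed on them (step 9) and then enlarged to the third pyran ring (step 10).

Key step: step 10

Assumption: (2R,3R)-fustin is bought as the single natural enantiomer. The antipode of the chiral phosphoric acid in step 7 is the one that gives the R-configured methine (written as (R)-TRIP, the 3,3'-bis(2,4,6-triisopropylphenyl)-BINOL hydrogen phosphate); the sense of induction has to be assigned on the first run and the other antipode taken if needed.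

**Route**

Step 1
Reactants: 1 (2R,3R)-fustin
Product: 2 (2R,3S,4R)-mollisacacidin (2,3-trans-3,4-trans-flavan-3,4,7,3',4'-pentaol)
Conditions: NaBH4, MeOH, 0 °C
Reagents that add atoms: none
Why: Hydride reduction of the aryl ketone with NaBH4, in which hydride should enter C4 to give mainly the 3,4-trans diol, while the C4 configuration is in any case erased when C4 is ionised in step 4.

Step 2
Reactants: 2 mollisacacidin
Product: 3 7,3',4'-tri-O-benzylmollisacacidin [(2R,3S,4R)-7-(benzyloxy)-2-[3,4-bis(benzyloxy)phenyl]chroman-3,4-diol]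
Conditions: BnBr (3.3 equiv), K2CO3, DMF, 25 °C, argon
Reagents that add atoms: benzyl bromide, BrCc1ccccc1
Why: Williamson ether synthesis in which K2CO3 deprotonates only the three phenols, so that the secondary 3-hydroxyl and the benzylic 4-hydroxyl stay free and no stereocentre is touched.

Step 3
Reactants: 4 (+)-catechin (2R,3S)
Product: 5 5,7,3',4'-tetra-O-benzyl-(+)-catechin
Conditions: BnBr (4.4 equiv), K2CO3, DMF, 0 → 25 °C, argon
Reagents that add atoms: benzyl bromide, BrCc1ccccc1
Why: Williamson ether synthesis of the four phenols under a base too weak to deprotonate the secondary 3-hydroxyl, which leaves both stereocentres untouched.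

Step 4
Reactants: 3 tri-O-benzylmollisacacidin; 5 tetra-O-benzylcatechin (3 equiv)
Product: 6 hepta-O-benzyl-fisetinidol-(4α→8)-catechin (upper unit 2R,3S,4S; lower unit 2R,3S; both 3-OH free)
Conditions: BF3·OEt2 (1.2 equiv), 4 Å molecular sieves, CH2Cl2, −20 → 0 °C; silica gel chromatography (excess 5 recovered)
Reagents that add atoms: none
Why: Lewis acid-mediated Friedel–Crafts alkylation (SN1) of the kind used to join benzylated flavan units, in which BF3 ionises the benzylic 4-hydroxyl of 3 to a cation stabilised by the para 7-benzyloxy group of ring A, the phloroglucinol-type ring of 5 attacks through C8, and the new C4 centre is set 3,4-trans (4α) by approach anti to the 3-hydroxyl; the excess of 5 suppresses a second alkylation of the product, and minor regio- and stereoisomers are removed by chromatography.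

Step 5
Reactants: 7 3,4-bis(benzyloxy)benzaldehyde
Product: 8 4-ethynyl-1,2-bis(benzyloxy)benzene
Conditions: Ohira–Bestmann reagent, K2CO3, MeOH, 25 °C
Reagents that add atoms: dimethyl (1-diazo-2-oxopropyl)phosphonate, COP(=O)(OC)C(=[N+]=[N-])C(C)=O
Why: The Ohira–Bestmann variant of the Seyferth–Gilbert homologation converts the aldehyde into the terminal alkyne under mild base that leaves the benzyl ethers untouched.

Step 6
Reactants: 8 4-ethynyl-1,2-bis(benzyloxy)benzene (2.1 equiv); 9 4-(benzyloxy)-2-hydroxybenzaldehyde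
Product: 11 rac-5-(benzyloxy)-2-{3-[3,4-bis(benzyloxy)phenyl]-1-hydroxyprop-2-yn-1-yl}phenol, via lithium acetylide 10 (not isolated)
Conditions: n-BuLi (2.1 equiv), THF, −78 °C; then 9, −78 → 0 °C; aq. NH4Cl
Reagents that add atoms: none
Why: 1,2-Addition of a lithium acetylide to an aldehyde, the first equivalent serving to deprotonate the phenol, in which the carbinol centre is formed racemic and is erased again in step 7.

Step 7
Reactants: 6 hepta-O-benzyl-fisetinidol-(4α→8)-catechin; 11 propargylic alcohol (1.5 equiv)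
Product: 13 C6-propargylated biflavanoid [ring D carries at C6 the (1R)-1-[4-(benzyloxy)-2-hydroxyphenyl]-3-[3,4-bis(benzyloxy)phenyl]prop-2-yn-1-yl group], via ortho-quinone methide 12 (not isolated)
Conditions: (R)-TRIP (10 mol %), 5 Å molecular sieves, CH2Cl2, 0 → 25 °C
Reagents that add atoms: none
Why: Chiral phosphoric acid-catalysed Friedel–Crafts-type 1,4-addition to an ortho-quinone methide made in situ, in which the acid dehydrates 11 and holds the quinone methide in its chiral pocket, C6 of ring D (the only unsubstituted position of the most electron-rich ring of 6) attacks the exocyclic carbon, and the new diarylmethine centre (R) is set by the catalyst.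

Step 8
Reactants: 13 C6-propargylated biflavanoid
Product: 14 (Z)-alkene [ring D carries at C6 the (1R,2Z)-1-[4-(benzyloxy)-2-hydroxyphenyl]-3-[3,4-bis(benzyloxy)phenyl]prop-2-en-1-yl group]
Conditions: H2 (1 atm), Lindlar catalyst (Pd/CaCO3 poisoned with Pb(OAc)2), quinoline, EtOAc, 25 °C
Reagents that add atoms: none
Why: Lindlar semi-hydrogenation adds H2 syn to give the (Z)-alkene and stops there, and the benzyl ethers and benzylic C–O bonds should not be cleaved on the poisoned catalyst.

Step 9
Reactants: 14 (Z)-alkene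
Product: 16 cis-dihydrobenzofuran carbinol [ring D carries at C6 the (2R,3R)-6-(benzyloxy)-2-{(R)-[3,4-bis(benzyloxy)phenyl](hydroxy)methyl}-2,3-dihydro-1-benzofuran-3-yl group], via cis-epoxide 15 (not isolated)
Conditions: dimethyldioxirane (DMDO, 1.2 equiv), acetone/CH2Cl2, −30 °C; then K2CO3 (0.2 equiv), MeOH, 0 → 25 °C
Reagents that add atoms: dimethyldioxirane, CC1(C)OO1
Why: Dioxirane epoxidation followed by a Baldwin-favoured 5-exo-tet phenoxide opening (SN2), in which allylic 1,3-strain of the (Z)-alkene holds the methine hydrogen in the alkene plane so that oxygen is delivered to the face flanked by the smaller 2-hydroxyaryl ring and away from the bulky ring D, and the phenoxide then inverts the proximal epoxide carbon to give the 2,3-cis dihydrobenzofuran.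

Step 10
Reactants: 16 cis-dihydrobenzofuran carbinol
Product: 17 deca-O-benzyl ether of the target [tri-O-benzyl-fisetinidol-(4α→8)-(tetra-O-benzylcatechin)-(6→4β)-tri-O-benzyl-fisetinidol; new unit 2R,3S,4R]
Conditions: TsOH·H2O (5 mol %), hexafluoroisopropanol (HFIP)/CH2Cl2 1:3, H2O (20 equiv), 25 °C, 5 mM
Reagents that add atoms: water, O
Why: Proposed new method: acid ionises the benzylic carbinol to a cation stabilised by the para benzyloxy group of the 3,4-bis(benzyloxy)phenyl ring, the neighbouring aryl ether oxygen O1 bridges it to an aryloxiranium ion, and water opens this ion at the former furan carbon, so that O1 ends on C2 and the new hydroxyl on C3 (flavan numbering; a 1,2-aryloxy shift with ring enlargement). The closest known reaction types are the Zn(OAc)2-mediated rearrangement–ring expansion of 2-(1-sulfonyloxyalkyl)tetrahydrofurans to 3-acyloxytetrahydropyrans and the aryloxiranium-mediated interconversion of 2,3-dihydrobenzofuran-2-ylmethyl and chroman-3-yl derivatives; what is new is a free benzylic hydroxyl as the leaving group with re-entry of water at the non-benzylic carbon. The pyran ring closes by 3-exo-tet bridging of O1 onto the benzylic cation followed by cleavage of the old O1–C3 bond, which amounts to a 6-endo O1–C2 closure. C3 is set by SN2-type inversion, water entering anti to the departing O1, which turns the cis relation of the furan substituents into the 3,4-cis (4β) relation, and C2 is set from the planar cation, where bridging on the face that puts ring B trans to the C3–C4 bond is favoured, so that both carbinol epimers should converge on the 2,3-trans flavan. The step needs attack at the ring carbon to win over return of water to the benzylic carbon, and this is secured by reversibility, because the benzylic alcohol re-ionises under the conditions whereas the non-benzylic 3-ol in the less strained six-membered ring does not. Dilute acid, water in excess and ambient temperature are chosen to keep E1 loss of the furan C–H and cleavage of the interflavanyl bonds slow.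

Step 11
Reactants: 17 deca-O-benzyl ether of the target
Product: 18 fisetinidol-(4α→8)-catechin-(6→4β)-fisetinidol (target CNP0289228.1)
Conditions: H2 (1 atm), Pd(OH)2/C, THF/MeOH/H2O 20:1:1, 25 °C
Reagents that add atoms: none
Why: Hydrogenolysis of the ten benzyl ethers over Pd(OH)2/C is the standard last step for benzylated proanthocyanidins, and the interflavanyl C–C bonds, the pyran C2–O1 bonds and all stereocentres should be unaffected at ambient pressure.

**Compound list**

1 | (2R,3R)-fustin, (2R,3R)-2-(3,4-dihydroxyphenyl)-3,7-dihydroxychroman-4-one | Oc1ccc2c(c1)O[C@H](c1ccc(O)c(O)c1)[C@@H](O)C2=O | starting material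
2 | (2R,3S,4R)-mollisacacidin, 2,3-trans-3,4-trans-2-(3,4-dihydroxyphenyl)chroman-3,4,7-triol | Oc1ccc2c(c1)O[C@H](c1ccc(O)c(O)c1)[C@@H](O)[C@@H]2O | intermediate
3 | 7,3',4'-tri-O-benzylmollisacacidin, (2R,3S,4R)-7-(benzyloxy)-2-[3,4-bis(benzyloxy)phenyl]chroman-3,4-diol | c1ccccc1COc1ccc2c(c1)O[C@H](c1ccc(OCc3ccccc3)c(OCc3ccccc3)c1)[C@@H](O)[C@@H]2O | intermediate
4 | (+)-catechin (2R,3S) | Oc1cc(O)c2c(c1)O[C@H](c1ccc(O)c(O)c1)[C@@H](O)C2 | starting material
5 | 5,7,3',4'-tetra-O-benzyl-(+)-catechin (3-OH free) | c1ccccc1COc1cc(OCc3ccccc3)c2c(c1)O[C@H](c1ccc(OCc3ccccc3)c(OCc3ccccc3)c1)[C@@H](O)C2 | intermediate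
6 | hepta-O-benzyl-fisetinidol-(4α→8)-catechin (all phenols benzylated, both 3-OH free, C6 of ring D unsubstituted; upper unit 2R,3S,4S; lower unit 2R,3S) | c1c(OCc3ccccc3)c2c(c([C@@H]3c4ccc(OCc5ccccc5)cc4O[C@H](c4ccc(OCc5ccccc5)c(OCc5ccccc5)c4)[C@H]3O)c1OCc1ccccc1)O[C@H](c1ccc(OCc3ccccc3)c(OCc3ccccc3)c1)[C@@H](O)C2 | intermediate
7 | 3,4-bis(benzyloxy)benzaldehyde | O=Cc1ccc(OCc2ccccc2)c(OCc2ccccc2)c1 | starting material
8 | 4-ethynyl-1,2-bis(benzyloxy)benzene | C#Cc1ccc(OCc2ccccc2)c(OCc2ccccc2)c1 | intermediate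
9 | 4-(benzyloxy)-2-hydroxybenzaldehyde | O=Cc1ccc(OCc2ccccc2)cc1O | starting material
10 | lithium [3,4-bis(benzyloxy)phenyl]acetylide (not isolated) | [Li]C#Cc1ccc(OCc2ccccc2)c(OCc2ccccc2)c1 | intermediate
11 | rac-5-(benzyloxy)-2-{3-[3,4-bis(benzyloxy)phenyl]-1-hydroxyprop-2-yn-1-yl}phenol | OC(C#Cc1ccc(OCc2ccccc2)c(OCc2ccccc2)c1)c1ccc(OCc2ccccc2)cc1O | intermediate
12 | alkynyl ortho-quinone methide, 3-(benzyloxy)-6-{3-[3,4-bis(benzyloxy)phenyl]prop-2-yn-1-ylidene}cyclohexa-2,4-dien-1-one (not isolated) | O=C1C=C(OCc2ccccc2)C=CC1=CC#Cc1ccc(OCc2ccccc2)c(OCc2ccccc2)c1 | intermediate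
13 | hepta-O-benzyl-fisetinidol-(4α→8)-catechin bearing at C6 of ring D the (1R)-1-[4-(benzyloxy)-2-hydroxyphenyl]-3-[3,4-bis(benzyloxy)phenyl]prop-2-yn-1-yl group | Oc1cc(OCc2ccccc2)ccc1[C@@H](C#Cc1ccc(OCc2ccccc2)c(OCc2ccccc2)c1)c1c(OCc3ccccc3)c2c(c([C@@H]3c4ccc(OCc5ccccc5)cc4O[C@H](c4ccc(OCc5ccccc5)c(OCc5ccccc5)c4)[C@H]3O)c1OCc1ccccc1)O[C@H](c1ccc(OCc3ccccc3)c(OCc3ccccc3)c1)[C@@H](O)C2 | intermediate
14 | hepta-O-benzyl-fisetinidol-(4α→8)-catechin bearing at C6 of ring D the (1R,2Z)-1-[4-(benzyloxy)-2-hydroxyphenyl]-3-[3,4-bis(benzyloxy)phenyl]prop-2-en-1-yl group | Oc1cc(OCc2ccccc2)ccc1[C@@H](/C=C\c1ccc(OCc2ccccc2)c(OCc2ccccc2)c1)c1c(OCc3ccccc3)c2c(c([C@@H]3c4ccc(OCc5ccccc5)cc4O[C@H](c4ccc(OCc5ccccc5)c(OCc5ccccc5)c4)[C@H]3O)c1OCc1ccccc1)O[C@H](c1ccc(OCc3ccccc3)c(OCc3ccccc3)c1)[C@@H](O)C2 | intermediate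
15 | hepta-O-benzyl-fisetinidol-(4α→8)-catechin bearing at C6 of ring D the (R)-[4-(benzyloxy)-2-hydroxyphenyl]{(2S,3R)-3-[3,4-bis(benzyloxy)phenyl]oxiran-2-yl}methyl group, cis-epoxide (not isolated) | Oc1cc(OCc2ccccc2)ccc1[C@@H]([C@@H]1O[C@@H]1c1ccc(OCc2ccccc2)c(OCc2ccccc2)c1)c1c(OCc3ccccc3)c2c(c([C@@H]3c4ccc(OCc5ccccc5)cc4O[C@H](c4ccc(OCc5ccccc5)c(OCc5ccccc5)c4)[C@H]3O)c1OCc1ccccc1)O[C@H](c1ccc(OCc3ccccc3)c(OCc3ccccc3)c1)[C@@H](O)C2 | intermediate
16 | hepta-O-benzyl-fisetinidol-(4α→8)-catechin bearing at C6 of ring D the (2R,3R)-6-(benzyloxy)-2-{(R)-[3,4-bis(benzyloxy)phenyl](hydroxy)methyl}-2,3-dihydro-1-benzofuran-3-yl group (2,3-cis) | O[C@H](c1ccc(OCc2ccccc2)c(OCc2ccccc2)c1)[C@@H]1Oc2cc(OCc3ccccc3)ccc2[C@@H]1c1c(OCc3ccccc3)c2c(c([C@@H]3c4ccc(OCc5ccccc5)cc4O[C@H](c4ccc(OCc5ccccc5)c(OCc5ccccc5)c4)[C@H]3O)c1OCc1ccccc1)O[C@H](c1ccc(OCc3ccccc3)c(OCc3ccccc3)c1)[C@@H](O)C2 | intermediate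
17 | deca-O-benzyl ether of the target (all ten phenols benzylated, three 3-OH free; C6-linked unit 2R,3S,4R) | c1ccccc1COc1ccc2c(c1)O[C@H](c1ccc(OCc3ccccc3)c(OCc3ccccc3)c1)[C@@H](O)[C@H]2c1c(OCc3ccccc3)c2c(c([C@@H]3c4ccc(OCc5ccccc5)cc4O[C@H](c4ccc(OCc5ccccc5)c(OCc5ccccc5)c4)[C@H]3O)c1OCc1ccccc1)O[C@H](c1ccc(OCc3ccccc3)c(OCc3ccccc3)c1)[C@@H](O)C2 | intermediate
18 | fisetinidol-(4α→8)-catechin-(6→4β)-fisetinidol, CNP0289228.1 | Oc1ccc2c(c1)O[C@H](c1ccc(O)c(O)c1)[C@@H](O)[C@H]2c1c(O)c2c(c([C@@H]3c4ccc(O)cc4O[C@H](c4ccc(O)c(O)c4)[C@H]3O)c1O)O[C@H](c1ccc(O)c(O)c1)[C@@H](O)C2 | target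

**Step count and risks**

Total step count: 11. Longest linear sequence: 8 steps (steps 1, 2, 4, 7, 8, 9, 10, 11).

Step 10 (key step, proposed new method). What may go wrong: the benzylic cation may lose the neighbouring furan C–H (E1, or a 1,2-hydride shift) and aromatise to the benzofuran, it may be trapped by a flanking benzyloxy oxygen of ring D, it may simply return to the benzylic alcohol faster than O1 bridges, or the new benzylic C2–O1 bond of the product may ionise in turn. The fallback sets out from 14 and comes back at 17, and it closes the pyran ring directly by known chemistry, without the furan. Thiyl radical-mediated isomerisation (PhSSPh cat., hν, benzene, 25 °C) should turn the (Z)-alkene into the (E)-alkene F1. Epoxidation with dimethyldioxirane (acetone/CH2Cl2, −30 °C) on the face of the 2-hydroxyaryl ring should give the trans-epoxide F2, which is not stored. Camphorsulfonic acid (5 mol %, CH2Cl2, −20 °C) then triggers the 6-endo-tet opening of the epoxide by the phenol at the benzylic carbon with inversion, the known epoxide route to 2,3-trans-flavan-3-ols, and this gives 17. Facial selectivity on the (E)-alkene is less secure than on the (Z)-alkene, so the diastereomer would have to be removed by chromatography.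

Step 7. What may go wrong: attack of the arene at the alkyne terminus of the quinone methide (allene formation), competing attack by the resorcinol-type ring A of the upper unit, or poor facial discrimination by the catalyst with a hindered nucleophile that has no phenolic hydrogen-bond donor. The fallback sets out from 6 and comes back at 13, with the polarity reversed. N-Bromosuccinimide in CH2Cl2 at −78 °C brominates the free C6 to give the C6-bromide F3. Bromine–lithium exchange (n-BuLi, excess to cover the two hydroxyls, THF, −78 °C) and addition to aldehyde 9 (as its sodium phenoxide, made with NaH) gives the diaryl carbinol F4 as a mixture of carbinol epimers. Alkyne 8 is lithiated and treated with B(OiPr)3, then HCl in ether, to give the diisopropyl alkynylboronate F5. F4 is then ionised to the ortho-quinone methide that carries ring D on its exocyclic carbon, and a chiral 3,3'-dibromo-BINOL catalyst delivers the alkynyl group of F5 to that carbon (diol-catalysed conjugate addition of boronates to ortho-quinone methides), which gives 13.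

Step 9. What may go wrong: poor facial selectivity of oxygen transfer, oxidation of the free phenol or of the electron-rich rings by the dioxirane, or acid-triggered 6-endo opening of the epoxide at the benzylic carbon before the base is added. The fallback sets out from 13 and comes back at 17. Base-mediated 5-exo-dig closure (K2CO3 cat., MeCN, 25 °C) gives the (Z)-2-benzylidene-2,3-dihydrobenzofuran F6, which is used at once because it can tautomerise to the benzofuran. Hydroboration (BH3·SMe2, THF, −20 °C) from the face anti to ring D places hydrogen on the furan carbon and boron on the benzylic carbon, and oxidation (NaBO3, THF/H2O) gives the cis-dihydrobenzofuran (S)-carbinol F7, the carbinol epimer of 16. F7 is taken through the conditions of step 10, in which the carbinol centre is erased (and F7 has, in addition, the configuration that leads to the 2,3-trans flavan even by a concerted double inversion), and so rejoins the route at 17.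

Further compounds
F1 | step 10 | (E)-alkene, hepta-O-benzyl-fisetinidol-(4α→8)-catechin bearing at C6 of ring D the (1R,2E)-1-[4-(benzyloxy)-2-hydroxyphenyl]-3-[3,4-bis(benzyloxy)phenyl]prop-2-en-1-yl group | Oc1cc(OCc2ccccc2)ccc1[C@@H](/C=C/c1ccc(OCc2ccccc2)c(OCc2ccccc2)c1)c1c(OCc3ccccc3)c2c(c([C@@H]3c4ccc(OCc5ccccc5)cc4O[C@H](c4ccc(OCc5ccccc5)c(OCc5ccccc5)c4)[C@H]3O)c1OCc1ccccc1)O[C@H](c1ccc(OCc3ccccc3)c(OCc3ccccc3)c1)[C@@H](O)C2
F2 | step 10 | trans-epoxide, hepta-O-benzyl-fisetinidol-(4α→8)-catechin bearing at C6 of ring D the (R)-[4-(benzyloxy)-2-hydroxyphenyl]{(2S,3S)-3-[3,4-bis(benzyloxy)phenyl]oxiran-2-yl}methyl group | Oc1cc(OCc2ccccc2)ccc1[C@@H]([C@@H]1O[C@H]1c1ccc(OCc2ccccc2)c(OCc2ccccc2)c1)c1c(OCc3ccccc3)c2c(c([C@@H]3c4ccc(OCc5ccccc5)cc4O[C@H](c4ccc(OCc5ccccc5)c(OCc5ccccc5)c4)[C@H]3O)c1OCc1ccccc1)O[C@H](c1ccc(OCc3ccccc3)c(OCc3ccccc3)c1)[C@@H](O)C2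
F3 | step 7 | C6-bromide, 6-bromo derivative of hepta-O-benzyl-fisetinidol-(4α→8)-catechin | Brc1c(OCc3ccccc3)c2c(c([C@@H]3c4ccc(OCc5ccccc5)cc4O[C@H](c4ccc(OCc5ccccc5)c(OCc5ccccc5)c4)[C@H]3O)c1OCc1ccccc1)O[C@H](c1ccc(OCc3ccccc3)c(OCc3ccccc3)c1)[C@@H](O)C2
F4 | step 7 | diaryl carbinol, hepta-O-benzyl-fisetinidol-(4α→8)-catechin bearing at C6 of ring D the [4-(benzyloxy)-2-hydroxyphenyl](hydroxy)methyl group (mixture of carbinol epimers) | Oc1cc(OCc2ccccc2)ccc1C(O)c1c(OCc3ccccc3)c2c(c([C@@H]3c4ccc(OCc5ccccc5)cc4O[C@H](c4ccc(OCc5ccccc5)c(OCc5ccccc5)c4)[C@H]3O)c1OCc1ccccc1)O[C@H](c1ccc(OCc3ccccc3)c(OCc3ccccc3)c1)[C@@H](O)C2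
F5 | step 7 | diisopropyl {[3,4-bis(benzyloxy)phenyl]ethynyl}boronate | CC(C)OB(OC(C)C)C#Cc1ccc(OCc2ccccc2)c(OCc2ccccc2)c1
F6 | step 9 | hepta-O-benzyl-fisetinidol-(4α→8)-catechin bearing at C6 of ring D the (3R,Z)-6-(benzyloxy)-2-[3,4-bis(benzyloxy)benzylidene]-2,3-dihydro-1-benzofuran-3-yl group | c1ccccc1COc1ccc(cc1OCc1ccccc1)/C=C1\Oc2cc(OCc3ccccc3)ccc2[C@@H]1c1c(OCc3ccccc3)c2c(c([C@@H]3c4ccc(OCc5ccccc5)cc4O[C@H](c4ccc(OCc5ccccc5)c(OCc5ccccc5)c4)[C@H]3O)c1OCc1ccccc1)O[C@H](c1ccc(OCc3ccccc3)c(OCc3ccccc3)c1)[C@@H](O)C2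
F7 | step 9 | carbinol epimer of 16, (S)-carbinol on the (2R,3R)-cis-dihydrobenzofuran | O[C@@H](c1ccc(OCc2ccccc2)c(OCc2ccccc2)c1)[C@@H]1Oc2cc(OCc3ccccc3)ccc2[C@@H]1c1c(OCc3ccccc3)c2c(c([C@@H]3c4ccc(OCc5ccccc5)cc4O[C@H](c4ccc(OCc5ccccc5)c(OCc5ccccc5)c4)[C@H]3O)c1OCc1ccccc1)O[C@H](c1ccc(OCc3ccccc3)c(OCc3ccccc3)c1)[C@@H](O)C2
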